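All runs are calculated on assumed constants.

In the midnight flask free monomer rises more slowly than the feed delivers it. From 2.50 h to 8.00 h the feed brings 36.7% of the charge, but the reading gains 7 percentage points.

| setting | midnight | autumn | flask |
|---|---|---|---|
| free monomer | 0.28 M (fed, over 15 h) | 0.28 M (fed, over 15 h) | 0.28 M (fed, over 15 h) |
| initiator | 0.56 mM | 0.56 mM | 0.56 mM |
| radical scavenger | 3.6 mM | 1.8 mM | 3.6 mM |
| remark | the very flask that is asked about, followed so far; the fed solution adds 1.0 times the starting volume | run made earlier; the fed solution adds 1.0 times the starting volume | the fed solution adds 1.0 times the starting volume |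
| time |  |  | 15 h |

| run | time / h | dormant form / % | free monomer / % | monomer in chains / % |
|---|---|---|---|---|
| midnight | 0.667 | 3 | 4 | 0 |
| midnight | 1.00 | 1 | 6 | 0 |
| midnight | 1.50 | 3 | 9 | 1 |
| midnight | 2.50 | 6 | 11 | 4 |
| midnight | 5.00 | 18 | 12 | 2 |
| midnight | 8.00 | 35 | 18 | 4 |
| autumn | 1.00 | 1 | 8 | 0 |
| autumn | 2.00 | 5 | 9 | 0 |
| autumn | 3.00 | 8 | 9 | 0 |
| autumn | 4.00 | 16 | 13 | 0 |
| autumn | 5.00 | 18 | 14 | 0 |
| autumn | 6.00 | 26 | 14 | 0 |

(readings scatter by 2 percentage points)

- how much dormant form the flask holds at 15 h, in percent of the free monomer charged
- how much free monomer the flask holds at 15 h, in percent of the free monomer charged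

I read these tables column against column. At 8.00 h the midnight flask shows 35% dormant form against 18% free monomer, so the dormant form is the resting state of the monomer. Monomer in chains reads 4%, with a scatter of 2 points. Twice the initiator charge is 1.12 mM, less than the 3.6 mM of scavenger, so I count chains as small.

I take the exchange as first order both ways. Once it keeps pace with a steady feed, the free monomer, counted in percent of the charge, climbs on a straight line. The midnight rise over the midnight feed gives 19.1%. I call this the tail share, the part of each further percent fed that stays free. A closed flask should end split by the same share.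

The autumn column is the check. That flask has less scavenger, and from 2.00 h to 6.00 h its readings give 18.8%.

So I continue the midnight flask from its last reading and reach 26.9% free monomer at 15 h, which leaves 73.1% dormant form.

The forecast differs from my reckoning. It says 78% dormant form (69% to 85%) and 19% free monomer (14% to 26%), on these grounds: “Extrapolating gives M(15 h) ≈ 9 + 11 ≈ 20 %, or about 19 % allowing for chains.” My free monomer lies above its range.

    2 growing radical → dead chain (k = 1.00 × 10⁷ M⁻¹ s⁻¹)
    initiator → 2 initiating radical (k = 3.19 × 10⁻⁴ min⁻¹)
    free monomer ⇌ dormant form (K = 3.42, k = 0.00999 min⁻¹)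
    free monomer + initiating radical → growing radical + monomer in chains (k = 1.36 × 10⁵ M⁻¹ s⁻¹)
    free monomer + growing radical → monomer in chains + growing radical, rate k5*[growing radical]*[free monomer] (k = 3.18 × 10⁵ M⁻¹ min⁻¹)
    growing radical + radical scavenger → ended chains (k = 3.18 × 10⁶ M⁻¹ s⁻¹)

The flask gives 29.3% free monomer and 70.6% dormant form, so free monomer lies above the forecast's range. The exchange has a relaxation half-life of 0.895 h, both ways together, which is short against the 15 h of feeding. From 7.50 h to 15 h this flask goes from 17.9% to 29.3% free monomer, a tail share of 22.6%. Read at 2.5 d, with the feed over, the same flask holds 22.6% free monomer.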